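**Strategy.** The route rests on taking ring C apart into a cyclobutenone and an alkyne. A Danheiser benzannulation between racemic 4-(benzyloxy)-3-ethoxycyclobutenone (ring C atoms C3–C6 with O3, O4, O5) and the ethynyl ether of the permethylated A–B phenol (C1, C2, with the B–O–C oxygen already in place) forms C2–C3, C1–C6 and C3–C4 in one operation. It exploits the resorcinol monoether pattern of ring C: aryloxy on C1 and hydroxyl on C3, meta across C2–H. O3, O4 and O5 emerge as phenol, benzyl ether and ethyl ether, so O4 alone is opened for ring D. Rings D to G follow by copper etherifications, then global dealkylation.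

Key step: step 7

Assumption: 2,4,6-trimethoxyphenol is taken as a catalogue compound. The A–B ether is made with the crowded ring as phenoxide and the open ring as bromide, because a di-ortho-substituted electron-rich aryl bromide and an unprotected hydroquinone are both poor partners in copper etherification.

**Step 1**
Reactants: 1 4-bromo-2,6-dimethoxyphenol
Product: 2 2-(benzyloxy)-5-bromo-1,3-dimethoxybenzene
Conditions: BnBr, K2CO3, DMF, 60 °C
Reagents that add atoms: benzyl bromide, BrCc1ccccc1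
Why: Williamson O-alkylation of the phenoxide with a benzylic bromide is reliable even for a 2,6-disubstituted phenol and masks the oxygen that later carries the alkyne.

**Step 2**
Reactants: 2 2-(benzyloxy)-5-bromo-1,3-dimethoxybenzene; 3 2,4,6-trimethoxyphenol
Product: 4 2-(benzyloxy)-1,3-dimethoxy-5-(2,4,6-trimethoxyphenoxy)benzene
Conditions: CuI (10 mol%), picolinic acid (20 mol%), K3PO4, DMSO, 90 °C, Ar
Reagents that add atoms: none
Why: Ullmann-type copper-catalysed diaryl ether synthesis in which the picolinic acid ligand lets the di-ortho-substituted phenoxide of 3 displace bromide from the sterically open C–Br of 2.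

**Step 3**
Reactants: 4 2-(benzyloxy)-1,3-dimethoxy-5-(2,4,6-trimethoxyphenoxy)benzene
Product: 5 2,6-dimethoxy-4-(2,4,6-trimethoxyphenoxy)phenol
Conditions: H2 (1 atm), 10% Pd/C, EtOAc–MeOH, rt
Reagents that add atoms: none
Why: Catalytic hydrogenolysis cleaves only the benzylic C–O bond, since methyl ethers and diaryl ethers are inert to Pd/C and hydrogen.

**Step 4**
Reactants: 5 2,6-dimethoxy-4-(2,4,6-trimethoxyphenoxy)phenol
Product: 6 2-{[(E)-1,2-dichloroethenyl]oxy}-1,3-dimethoxy-5-(2,4,6-trimethoxyphenoxy)benzene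
Conditions: Cl2C=CHCl, K2CO3, DMF, 70 °C
Reagents that add atoms: trichloroethylene, ClC=C(Cl)Cl
Why: Base-mediated anti addition of the phenoxide to dichloroacetylene formed in situ from trichloroethylene is the known route to (E)-1,2-dichlorovinyl aryl ethers and tolerates two ortho substituents because the electrophile is a slim sp carbon.

**Step 5**
Reactants: 6 2-{[(E)-1,2-dichloroethenyl]oxy}-1,3-dimethoxy-5-(2,4,6-trimethoxyphenoxy)benzene
Product: 9 2-(ethynyloxy)-1,3-dimethoxy-5-(2,4,6-trimethoxyphenoxy)benzene, via chloroethynyl ether 7 (not isolated), via lithium acetylide 8 (not isolated)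
Conditions: n-BuLi (2.3 equiv), THF, −78 → −40 °C; H2O, −78 °C; used at once as a toluene solution
Reagents that add atoms: none
Why: Dehydrochlorination followed by chlorine–lithium exchange is the established conversion of 1,2-dichlorovinyl ethers into lithium alkynyl ethers, and cold protonation should give the terminal aryl ethynyl ether, which the two ortho methoxy groups shield against polymerisation.

**Step 6**
Reactants: 10 benzyloxyacetyl chloride; 11 ethoxyacetylene
Product: 13 4-(benzyloxy)-3-ethoxycyclobut-2-en-1-one (racemic), via benzyloxyketene 12 (not isolated)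
Conditions: Et3N (slow addition), 11 (2.5 equiv), Et2O, 0 °C → rt
Reagents that add atoms: none
Why: Dehydrohalogenation gives an alkoxyketene that undergoes [2+2] cycloaddition with the ynol ether, the alkyne CH bonding to the ketene carbonyl carbon so that ethoxy ends on C3 and benzyloxy on C4; the C4 stereocentre is formed racemic and is erased in step 7.

**Step 7**
Reactants: 9 2-(ethynyloxy)-1,3-dimethoxy-5-(2,4,6-trimethoxyphenoxy)benzene; 13 4-(benzyloxy)-3-ethoxycyclobut-2-en-1-one (racemic)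
Product: 18 2-(benzyloxy)-3-ethoxy-5-[2,6-dimethoxy-4-(2,4,6-trimethoxyphenoxy)phenoxy]phenol, via vinylketene 14 (not isolated), via vinylcyclobutenone 15 (not isolated), via dienylketene 16 (not isolated), via cyclohexadienone 17 (not isolated)
Conditions: 13 (2 equiv), toluene (degassed), 80 → 110 °C, sealed tube, Ar; then K2CO3, MeOH, rt
Reagents that add atoms: none
Why: Heating opens 13 by 4π electrocyclic ring opening (benzyloxy turning outward) to vinylketene 14, whose ketene C=C undergoes [2+2] cycloaddition with the electron-rich alkyne of 9 to give 15 (bonds C2–C3 and C1–C6 of ring C), and 15 reopens to dienylketene 16. Ring C is then closed by a thermal disrotatory 6π electrocyclisation of 16 that forms C3–C4, and dienone 17 tautomerises to phenol 18. The closest known reaction type is the Danheiser benzannulation of cyclobutenones with alkoxy- and siloxyacetylenes, of which an aryloxyacetylene is a less electron-rich member. No stereocentre survives, because C4 of 13 and the sp3 carbons of 15 and 17 all become aromatic carbons. The one selectivity needed is the orientation of the ketene–alkyne cycloaddition, and the ether oxygen secures it by making the alkyne CH the nucleophilic terminus that bonds to the electrophilic ketene carbonyl carbon, which places aryloxy meta to the new hydroxyl. Cyclobutenone 13 is used in excess because 9 is the costly partner, and the carbonate methanolysis should release any 18 that was acylated by surplus ketene.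

**Step 8**
Reactants: 18 2-(benzyloxy)-3-ethoxy-5-[2,6-dimethoxy-4-(2,4,6-trimethoxyphenoxy)phenoxy]phenol
Product: 19 2-(benzyloxy)-1-ethoxy-3-methoxy-5-[2,6-dimethoxy-4-(2,4,6-trimethoxyphenoxy)phenoxy]benzene
Conditions: MeI, K2CO3, acetone, 50 °C
Reagents that add atoms: iodomethane, CI
Why: Williamson methylation of the only free phenol fixes O3 of ring C as a methyl ether while the benzyl ether on O4 stays orthogonal.

**Step 9**
Reactants: 19 2-(benzyloxy)-1-ethoxy-3-methoxy-5-[2,6-dimethoxy-4-(2,4,6-trimethoxyphenoxy)phenoxy]benzene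
Product: 20 2-ethoxy-6-methoxy-4-[2,6-dimethoxy-4-(2,4,6-trimethoxyphenoxy)phenoxy]phenol
Conditions: H2 (1 atm), 10% Pd/C, EtOAc–EtOH, rt
Reagents that add atoms: none
Why: Hydrogenolysis removes the single benzyl group and uncovers only the C4 hydroxyl of ring C, flanked by methoxy and ethoxy.

**Step 10**
Reactants: 21 5-bromo-1,2,3-trimethoxybenzene
Product: 23 6-bromo-2,3,4-trimethoxybenzaldehyde, via chloro(methoxy)methyl arene 22 (not isolated)
Conditions: Cl2CHOMe, TiCl4, CH2Cl2, −10 → 0 °C; then H2O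
Reagents that add atoms: dichloromethyl methyl ether, COC(Cl)Cl; water, O
Why: Rieche formylation (electrophilic aromatic substitution) can only attack the two equivalent free positions, para to one methoxy and ortho to bromine, so hydrolysis should give a single aldehyde with CHO between Br and OMe.

**Step 11**
Reactants: 20 2-ethoxy-6-methoxy-4-[2,6-dimethoxy-4-(2,4,6-trimethoxyphenoxy)phenoxy]phenol; 23 6-bromo-2,3,4-trimethoxybenzaldehyde
Product: 24 6-{2-ethoxy-6-methoxy-4-[2,6-dimethoxy-4-(2,4,6-trimethoxyphenoxy)phenoxy]phenoxy}-2,3,4-trimethoxybenzaldehyde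
Conditions: CuI (20 mol%), picolinic acid (40 mol%), K3PO4, DMSO, 90 °C, Ar
Reagents that add atoms: none
Why: Ullmann diaryl ether coupling in which the ortho formyl group activates the C–Br bond toward copper and the picolinic acid ligand copes with the di-ortho-substituted phenoxide, while the non-enolisable aldehyde tolerates phosphate base.

**Step 12**
Reactants: 24 6-{2-ethoxy-6-methoxy-4-[2,6-dimethoxy-4-(2,4,6-trimethoxyphenoxy)phenoxy]phenoxy}-2,3,4-trimethoxybenzaldehyde
Product: 26 6-{2-ethoxy-6-methoxy-4-[2,6-dimethoxy-4-(2,4,6-trimethoxyphenoxy)phenoxy]phenoxy}-2,3,4-trimethoxyphenol, via aryl formate 25 (not isolated)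
Conditions: 30% H2O2, H2SO4 (cat.), MeOH, rt
Reagents that add atoms: hydrogen peroxide, OO
Why: Acid-catalysed Dakin oxidation, in which peroxide addition to the carbonyl and 1,2-shift of the very electron-rich aryl group (ortho and para methoxy) give a formate that is methanolysed in the flask, turns the formyl carbon into the ring D hydroxyl without touching the ethers.

**Step 13**
Reactants: 27 (3,4,5-trimethoxyphenyl)boronic acid; 1 4-bromo-2,6-dimethoxyphenol
Product: 28 5-bromo-1,3-dimethoxy-2-(3,4,5-trimethoxyphenoxy)benzene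
Conditions: Cu(OAc)2 (30 mol%), pyridine, 4 Å MS, O2 (1 atm), CH2Cl2, rt
Reagents that add atoms: none
Why: Chan–Lam oxidative coupling joins the aryl group of the boronic acid to the phenolic oxygen at room temperature, accepts di-ortho-substituted phenols and leaves the C–Br bond intact for later use.

**Step 14**
Reactants: 28 5-bromo-1,3-dimethoxy-2-(3,4,5-trimethoxyphenoxy)benzene
Product: 31 [3,5-dimethoxy-4-(3,4,5-trimethoxyphenoxy)phenyl]boronic acid, via aryllithium 29 (not isolated), via lithium triisopropoxyborate 30 (not isolated)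
Conditions: n-BuLi, THF, −78 °C; B(OiPr)3, −78 °C → rt; 1 M HCl
Reagents that add atoms: triisopropyl borate, CC(C)OB(OC(C)C)OC(C)C; water, O
Why: Bromine–lithium exchange at −78 °C outpaces ortho-lithiation next to the methoxy groups, and borate trapping with acidic hydrolysis is the standard boronic acid synthesis.

**Step 15**
Reactants: 31 [3,5-dimethoxy-4-(3,4,5-trimethoxyphenoxy)phenyl]boronic acid; 1 4-bromo-2,6-dimethoxyphenol
Product: 32 5-bromo-2-[3,5-dimethoxy-4-(3,4,5-trimethoxyphenoxy)phenoxy]-1,3-dimethoxybenzene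
Conditions: Cu(OAc)2 (30 mol%), pyridine, 4 Å MS, O2 (1 atm), CH2Cl2, rt
Reagents that add atoms: none
Why: A second Chan–Lam coupling forms the C–O bond at the hindered phenol oxygen and keeps the aryl bromide that step 16 needs.

**Step 16**
Reactants: 26 6-{2-ethoxy-6-methoxy-4-[2,6-dimethoxy-4-(2,4,6-trimethoxyphenoxy)phenoxy]phenoxy}-2,3,4-trimethoxyphenol; 32 5-bromo-2-[3,5-dimethoxy-4-(3,4,5-trimethoxyphenoxy)phenoxy]-1,3-dimethoxybenzene
Product: 33 1-{2-ethoxy-6-methoxy-4-[2,6-dimethoxy-4-(2,4,6-trimethoxyphenoxy)phenoxy]phenoxy}-2-{3,5-dimethoxy-4-[3,5-dimethoxy-4-(3,4,5-trimethoxyphenoxy)phenoxy]phenoxy}-3,4,5-trimethoxybenzene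
Conditions: CuI (30 mol%), picolinic acid (60 mol%), K3PO4, DMSO, 100 °C, Ar
Reagents that add atoms: none
Why: Ullmann fragment coupling of a di-ortho-substituted phenoxide with an unhindered aryl bromide, the combination for which the CuI–picolinic acid system is suited, with no other reactive group present.

**Step 17**
Reactants: 33 the hexadecamethyl monoethyl ether of the target (name as in step 16)
Product: 34 2-[4-(4-{2-[3,5-dihydroxy-4-(3,5-dihydroxy-4-(3,4,5-trihydroxyphenoxy)phenoxy)phenoxy]-3,4,5-trihydroxyphenoxy}-3,5-dihydroxyphenoxy)-3,5-dihydroxyphenoxy]benzene-1,3,5-triol (CNP0304148.0)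
Conditions: BBr3 (excess), CH2Cl2, −78 °C → rt, Ar; then degassed H2O
Reagents that add atoms: none
Why: Lewis-acid ether cleavage, in which BBr3 complexes each alkyl aryl ether oxygen and bromide removes the methyl or ethyl group by SN2, should free all seventeen hydroxyls while the six diaryl ether bonds, which offer no alkyl carbon, persist.

**Compound list**

1 | 4-bromo-2,6-dimethoxyphenol | COc1cc(Br)cc(OC)c1O | starting material
2 | 2-(benzyloxy)-5-bromo-1,3-dimethoxybenzene | COc1cc(Br)cc(OC)c1OCc1ccccc1 | intermediate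
3 | 2,4,6-trimethoxyphenol | COc1cc(OC)c(O)c(OC)c1 | starting material
4 | 2-(benzyloxy)-1,3-dimethoxy-5-(2,4,6-trimethoxyphenoxy)benzene | COc1cc(OC)c(Oc2cc(OC)c(OCc3ccccc3)c(OC)c2)c(OC)c1 | intermediate
5 | 2,6-dimethoxy-4-(2,4,6-trimethoxyphenoxy)phenol | COc1cc(OC)c(Oc2cc(OC)c(O)c(OC)c2)c(OC)c1 | intermediate
6 | 2-{[(E)-1,2-dichloroethenyl]oxy}-1,3-dimethoxy-5-(2,4,6-trimethoxyphenoxy)benzene | Cl/C=C(Cl)\Oc1c(OC)cc(Oc2c(OC)cc(OC)cc2OC)cc1OC | intermediate
7 | 2-[(chloroethynyl)oxy]-1,3-dimethoxy-5-(2,4,6-trimethoxyphenoxy)benzene | ClC#COc1c(OC)cc(Oc2c(OC)cc(OC)cc2OC)cc1OC | intermediate (not isolated)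
8 | lithium 2-[2,6-dimethoxy-4-(2,4,6-trimethoxyphenoxy)phenoxy]ethynide | [Li]C#COc1c(OC)cc(Oc2c(OC)cc(OC)cc2OC)cc1OC | intermediate (not isolated)
9 | 2-(ethynyloxy)-1,3-dimethoxy-5-(2,4,6-trimethoxyphenoxy)benzene | C#COc1c(OC)cc(Oc2c(OC)cc(OC)cc2OC)cc1OC | intermediate
10 | benzyloxyacetyl chloride | O=C(Cl)COCc1ccccc1 | starting material
11 | ethoxyacetylene | C#COCC | starting material
12 | benzyloxyketene | O=C=COCc1ccccc1 | intermediate (not isolated)
13 | 4-(benzyloxy)-3-ethoxycyclobut-2-en-1-one (racemic) | CCOC1=CC(=O)C1OCc1ccccc1 | intermediate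
14 | (3Z)-4-(benzyloxy)-3-ethoxybuta-1,3-dien-1-one | O=C=C/C(OCC)=C/OCc1ccccc1 | intermediate (not isolated)
15 | 4-[(Z)-2-(benzyloxy)-1-ethoxyethenyl]-3-[2,6-dimethoxy-4-(2,4,6-trimethoxyphenoxy)phenoxy]cyclobut-2-en-1-one (racemic) | O=C1C=C(Oc2c(OC)cc(Oc3c(OC)cc(OC)cc3OC)cc2OC)C1/C(OCC)=C/OCc1ccccc1 | intermediate (not isolated)
16 | (3E,5Z)-6-(benzyloxy)-5-ethoxy-3-[2,6-dimethoxy-4-(2,4,6-trimethoxyphenoxy)phenoxy]hexa-1,3,5-trien-1-one | O=C=C/C(Oc1c(OC)cc(Oc2c(OC)cc(OC)cc2OC)cc1OC)=C\C(OCC)=C\OCc1ccccc1 | intermediate (not isolated)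
17 | 6-(benzyloxy)-5-ethoxy-3-[2,6-dimethoxy-4-(2,4,6-trimethoxyphenoxy)phenoxy]cyclohexa-2,4-dien-1-one (racemic) | O=C1C=C(Oc2c(OC)cc(Oc3c(OC)cc(OC)cc3OC)cc2OC)C=C(OCC)C1OCc1ccccc1 | intermediate (not isolated)
18 | 2-(benzyloxy)-3-ethoxy-5-[2,6-dimethoxy-4-(2,4,6-trimethoxyphenoxy)phenoxy]phenol | CCOc1cc(Oc2c(OC)cc(Oc3c(OC)cc(OC)cc3OC)cc2OC)cc(O)c1OCc1ccccc1 | intermediate
19 | 2-(benzyloxy)-1-ethoxy-3-methoxy-5-[2,6-dimethoxy-4-(2,4,6-trimethoxyphenoxy)phenoxy]benzene | CCOc1cc(Oc2c(OC)cc(Oc3c(OC)cc(OC)cc3OC)cc2OC)cc(OC)c1OCc1ccccc1 | intermediate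
20 | 2-ethoxy-6-methoxy-4-[2,6-dimethoxy-4-(2,4,6-trimethoxyphenoxy)phenoxy]phenol | CCOc1cc(Oc2c(OC)cc(Oc3c(OC)cc(OC)cc3OC)cc2OC)cc(OC)c1O | intermediate
21 | 5-bromo-1,2,3-trimethoxybenzene | COc1cc(Br)cc(OC)c1OC | starting material
22 | 1-bromo-2-[chloro(methoxy)methyl]-3,4,5-trimethoxybenzene (racemic) | COc1cc(Br)c(C(Cl)OC)c(OC)c1OC | intermediate (not isolated)
23 | 6-bromo-2,3,4-trimethoxybenzaldehyde | COc1cc(Br)c(C=O)c(OC)c1OC | intermediate
24 | 6-{2-ethoxy-6-methoxy-4-[2,6-dimethoxy-4-(2,4,6-trimethoxyphenoxy)phenoxy]phenoxy}-2,3,4-trimethoxybenzaldehyde | CCOc1cc(Oc2c(OC)cc(Oc3c(OC)cc(OC)cc3OC)cc2OC)cc(OC)c1Oc1cc(OC)c(OC)c(OC)c1C=O | intermediate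
25 | 6-{2-ethoxy-6-methoxy-4-[2,6-dimethoxy-4-(2,4,6-trimethoxyphenoxy)phenoxy]phenoxy}-2,3,4-trimethoxyphenyl formate | CCOc1cc(Oc2c(OC)cc(Oc3c(OC)cc(OC)cc3OC)cc2OC)cc(OC)c1Oc1cc(OC)c(OC)c(OC)c1OC=O | intermediate (not isolated)
26 | 6-{2-ethoxy-6-methoxy-4-[2,6-dimethoxy-4-(2,4,6-trimethoxyphenoxy)phenoxy]phenoxy}-2,3,4-trimethoxyphenol | CCOc1cc(Oc2c(OC)cc(Oc3c(OC)cc(OC)cc3OC)cc2OC)cc(OC)c1Oc1cc(OC)c(OC)c(OC)c1O | intermediate
27 | (3,4,5-trimethoxyphenyl)boronic acid | COc1cc(B(O)O)cc(OC)c1OC | starting material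
28 | 5-bromo-1,3-dimethoxy-2-(3,4,5-trimethoxyphenoxy)benzene | COc1cc(Br)cc(OC)c1Oc1cc(OC)c(OC)c(OC)c1 | intermediate
29 | [3,5-dimethoxy-4-(3,4,5-trimethoxyphenoxy)phenyl]lithium | [Li]c1cc(OC)c(Oc2cc(OC)c(OC)c(OC)c2)c(OC)c1 | intermediate (not isolated)
30 | lithium triisopropoxy[3,5-dimethoxy-4-(3,4,5-trimethoxyphenoxy)phenyl]borate | [Li+].CC(C)O[B-](OC(C)C)(OC(C)C)c1cc(OC)c(Oc2cc(OC)c(OC)c(OC)c2)c(OC)c1 | intermediate (not isolated)
31 | [3,5-dimethoxy-4-(3,4,5-trimethoxyphenoxy)phenyl]boronic acid | OB(O)c1cc(OC)c(Oc2cc(OC)c(OC)c(OC)c2)c(OC)c1 | intermediate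
32 | 5-bromo-2-[3,5-dimethoxy-4-(3,4,5-trimethoxyphenoxy)phenoxy]-1,3-dimethoxybenzene | COc1cc(Br)cc(OC)c1Oc1cc(OC)c(Oc2cc(OC)c(OC)c(OC)c2)c(OC)c1 | intermediate
33 | 1-{2-ethoxy-6-methoxy-4-[2,6-dimethoxy-4-(2,4,6-trimethoxyphenoxy)phenoxy]phenoxy}-2-{3,5-dimethoxy-4-[3,5-dimethoxy-4-(3,4,5-trimethoxyphenoxy)phenoxy]phenoxy}-3,4,5-trimethoxybenzene | CCOc1cc(Oc2c(OC)cc(Oc3c(OC)cc(OC)cc3OC)cc2OC)cc(OC)c1Oc1cc(OC)c(OC)c(OC)c1Oc1cc(OC)c(Oc2cc(OC)c(Oc3cc(OC)c(OC)c(OC)c3)c(OC)c2)c(OC)c1 | intermediate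
34 | 2-[4-(4-{2-[3,5-dihydroxy-4-(3,5-dihydroxy-4-(3,4,5-trihydroxyphenoxy)phenoxy)phenoxy]-3,4,5-trihydroxyphenoxy}-3,5-dihydroxyphenoxy)-3,5-dihydroxyphenoxy]benzene-1,3,5-triol (CNP0304148.0, achiral) | Oc1cc(O)c(Oc2cc(O)c(Oc3cc(O)c(Oc4cc(O)c(O)c(O)c4Oc4cc(O)c(Oc5cc(O)c(Oc6cc(O)c(O)c(O)c6)c(O)c5)c(O)c4)c(O)c3)c(O)c2)c(O)c1 | target

**Step count and risk**

Total steps: 17. Longest linear sequence: 12 steps (steps 1, 2, 3, 4, 5, 7, 8, 9, 11, 12, 16, 17).

The three steps most likely to fail: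

Step 7. The terminal aryl ethynyl ether may polymerise, or the alkoxy-substituted vinylketene may dimerise or be consumed by acylation, before the ketene–alkyne cycloaddition takes place, so that ring C is not formed. The fallback builds ring C as a preformed monomer and attaches it by the copper etherification already used for rings A and B. It sets out from 5 and returns at 19. Commercial 5-bromo-2-hydroxy-3-methoxybenzaldehyde is benzylated (BnBr, K2CO3, DMF) to 2-(benzyloxy)-5-bromo-3-methoxybenzaldehyde F1. Acid-catalysed Dakin oxidation (H2O2, cat. H2SO4, MeOH) passes through 2-(benzyloxy)-5-bromo-3-methoxyphenyl formate F2 to 2-(benzyloxy)-5-bromo-3-methoxyphenol F3. Ethylation (EtI, K2CO3, acetone) gives 2-(benzyloxy)-5-bromo-1-ethoxy-3-methoxybenzene F4. Ullmann coupling of 5 with F4 (CuI, picolinic acid, K3PO4, DMSO, 90 °C) should give 19 directly.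

Step 16. The crowded phenoxide of 26, flanked by an aryloxy and a methoxy group, may bind copper too slowly to displace bromide from 32 at a useful rate, so that at 100 °C reduction of the bromide and decomposition of both fragments take over. The fallback turns the electrophile into a boron nucleophile and couples oxidatively at room temperature. It sets out from 32 and returns at 33. Bromine–lithium exchange (n-BuLi, THF, −78 °C) gives {3,5-dimethoxy-4-[3,5-dimethoxy-4-(3,4,5-trimethoxyphenoxy)phenoxy]phenyl}lithium F5. Triisopropyl borate converts it into lithium triisopropoxy{3,5-dimethoxy-4-[3,5-dimethoxy-4-(3,4,5-trimethoxyphenoxy)phenoxy]phenyl}borate F6, and acid hydrolysis gives {3,5-dimethoxy-4-[3,5-dimethoxy-4-(3,4,5-trimethoxyphenoxy)phenoxy]phenyl}boronic acid F7. Chan–Lam coupling of F7 with 26 (Cu(OAc)2, pyridine, 4 Å MS, O2, CH2Cl2, rt) should give 33.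

Step 17. Cleavage may stall at some of the seventeen ether sites, and the free polyphenol may oxidise in air or be lost by adsorption during isolation, giving an inseparable mixture. The fallback is a two-stage end game through a stable ester. It sets out from 33 and returns at 34. After exhaustive BBr3 cleavage and quench under argon, the crude phenol is not purified but acetylated (Ac2O, pyridine, DMAP) to the heptadecaacetate of the target F8. This ester can be chromatographed on silica, where under-cleaved congeners are removed. Zemplén deacetylation (cat. NaOMe, degassed MeOH, then acidic resin) should then release 34 as the last, mild operation.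

**Further compounds**

F1 | step 7 | 2-(benzyloxy)-5-bromo-3-methoxybenzaldehyde | COc1cc(Br)cc(C=O)c1OCc1ccccc1
F2 | step 7 | 2-(benzyloxy)-5-bromo-3-methoxyphenyl formate | COc1cc(Br)cc(OC=O)c1OCc1ccccc1
F3 | step 7 | 2-(benzyloxy)-5-bromo-3-methoxyphenol | COc1cc(Br)cc(O)c1OCc1ccccc1
F4 | step 7 | 2-(benzyloxy)-5-bromo-1-ethoxy-3-methoxybenzene | CCOc1cc(Br)cc(OC)c1OCc1ccccc1
F5 | step 16 | {3,5-dimethoxy-4-[3,5-dimethoxy-4-(3,4,5-trimethoxyphenoxy)phenoxy]phenyl}lithium | [Li]c1cc(OC)c(Oc2cc(OC)c(Oc3cc(OC)c(OC)c(OC)c3)c(OC)c2)c(OC)c1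
F6 | step 16 | lithium triisopropoxy{3,5-dimethoxy-4-[3,5-dimethoxy-4-(3,4,5-trimethoxyphenoxy)phenoxy]phenyl}borate | [Li+].CC(C)O[B-](OC(C)C)(OC(C)C)c1cc(OC)c(Oc2cc(OC)c(Oc3cc(OC)c(OC)c(OC)c3)c(OC)c2)c(OC)c1
F7 | step 16 | {3,5-dimethoxy-4-[3,5-dimethoxy-4-(3,4,5-trimethoxyphenoxy)phenoxy]phenyl}boronic acid | OB(O)c1cc(OC)c(Oc2cc(OC)c(Oc3cc(OC)c(OC)c(OC)c3)c(OC)c2)c(OC)c1
F8 | step 17 | heptadecaacetate of the target (all seventeen hydroxyls as acetates) | CC(=O)Oc1cc(OC(C)=O)c(Oc2cc(OC(C)=O)c(Oc3cc(OC(C)=O)c(Oc4cc(OC(C)=O)c(OC(C)=O)c(OC(C)=O)c4Oc4cc(OC(C)=O)c(Oc5cc(OC(C)=O)c(Oc6cc(OC(C)=O)c(OC(C)=O)c(OC(C)=O)c6)c(OC(C)=O)c5)c(OC(C)=O)c4)c(OC(C)=O)c3)c(OC(C)=O)c2)c(OC(C)=O)c1
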